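The cyclohexene ring (indene C3a, C4, C5, C6, C7, C7a) is cut by a retro-Diels–Alder disconnection of C4–C5 and C3a–C7a: its C6=C7 alkene lies between the quaternary C5 and C7a, and the carboxyl-bearing C4 is the α-carbon of an (E)-enal dienophile. One intramolecular Diels–Alder reaction of an open-chain hexaenal therefore closes the cyclohexene and, through the (Z)-alkene tether that becomes C2=C3, the cyclopentene at once, and sets four stereocentres (two adjacent quaternary) from the single C1 methyl centre. The precursor is a linear (2E,4Z,7E,9E,11E,13E)-hexaenol built from methyl (S)-3-hydroxy-2-methylpropanoate by olefinations and one cross-coupling; its oxidation triggers the key step.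

Key step: step 9

Remark: ring atoms are numbered as in 1H-indene (C1 is the methyl-bearing sp3 carbon of the cyclopentene, C4 the carboxyl-bearing carbon); ylide 10 is taken to be purchasable like its lower homologue 7; where a name and a SMILES string differ, the SMILES string is meant.

Step 1
Reactants: 1 methyl (S)-3-hydroxy-2-methylpropanoate
Product: 2 methyl (S)-3-[(tert-butyldimethylsilyl)oxy]-2-methylpropanoate
Conditions: TBSCl, imidazole, CH2Cl2, 0 °C → rt
Reagents that add atoms: tert-butyldimethylsilyl chloride, CC(C)(C)[Si](C)(C)Cl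
Why: Silyl ether formation on the unhindered primary alcohol (silylation) masks it for the ester reduction and does not touch the stereocentre.

Step 2
Reactants: 2 methyl (S)-3-[(tert-butyldimethylsilyl)oxy]-2-methylpropanoate
Product: 3 (S)-3-[(tert-butyldimethylsilyl)oxy]-2-methylpropanal
Conditions: i-Bu2AlH (1.1 equiv), CH2Cl2, −78 °C; MeOH quench, aqueous work-up
Reagents that add atoms: none
Why: Partial ester reduction with i-Bu2AlH at −78 °C stops at the aluminium hemiacetal, which collapses to the α-chiral aldehyde only on work-up, so the stereocentre should be kept if the aldehyde is used cold and at once.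

Step 3
Reactants: 3 (S)-3-[(tert-butyldimethylsilyl)oxy]-2-methylpropanal; 4 propyltriphenylphosphonium bromide
Product: 5 tert-butyl{[(2R,3Z)-4-iodo-2-methylhex-3-en-1-yl]oxy}dimethylsilane
Conditions: 4, n-BuLi, THF, 0 °C → rt; I2, −78 °C; NaN(SiMe3)2, −20 °C; then 3, −78 °C → rt, dark
Reagents that add atoms: iodine, [I][I]
Why: Zhao-type α-iodo Wittig olefination, in which the non-stabilised iodo ylide made in the flask adds to the aldehyde under kinetic control to give the (Z)-iodoalkene (iodine cis to the chain), the geometry that later becomes the tether alkene.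

Step 4
Reactants: 5 tert-butyl{[(2R,3Z)-4-iodo-2-methylhex-3-en-1-yl]oxy}dimethylsilane
Product: 6 (2R,3Z)-4-iodo-2-methylhex-3-en-1-ol
Conditions: camphorsulfonic acid (cat.), MeOH, 0 °C → rt
Reagents that add atoms: none
Why: Acid-catalysed methanolysis (desilylation) frees the primary alcohol while the vinyl iodide and the allylic stereocentre are inert to the mild acid.

Step 5
Reactants: 6 (2R,3Z)-4-iodo-2-methylhex-3-en-1-ol; 7 2-(triphenylphosphoranylidene)propanal
Product: 9 (2E,4S,5Z)-6-iodo-2,4-dimethylocta-2,5-dienal, via iodo aldehyde 8 (not isolated)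
Conditions: Dess–Martin periodinane, NaHCO3, CH2Cl2, 0 °C; filter cold, exchange solvent; 7, toluene, 60 °C, dark
Reagents that add atoms: none
Why: Dess–Martin oxidation gives the β,γ-unsaturated aldehyde, which is taken on at once in a Wittig olefination with the stabilised formyl ylide to give the (E)-2-methyl enal under thermodynamic (E) control, so that the labile α-stereocentre is exposed only briefly and to no strong base.

Step 6
Reactants: 9 (2E,4S,5Z)-6-iodo-2,4-dimethylocta-2,5-dienal; 10 2-(triphenylphosphoranylidene)butanal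
Product: 11 (2E,4E,6S,7Z)-2-ethyl-8-iodo-4,6-dimethyldeca-2,4,7-trienal
Conditions: 10, toluene, 100 °C, dark
Reagents that add atoms: none
Why: A second Wittig olefination with the stabilised α-ethyl formyl ylide extends the enal to the (2E,4E)-dienal, the (E) preference placing the ethyl group cis to the chain as the later diene terminus requires.

Step 7
Reactants: 11 (2E,4E,6S,7Z)-2-ethyl-8-iodo-4,6-dimethyldeca-2,4,7-trienal; 12 diethyl [(2E)-3-phenylprop-2-en-1-yl]phosphonate
Product: 13 [(1E,3E,5E,7E,9S,10Z)-5-ethyl-11-iodo-7,9-dimethyltrideca-1,3,5,7,10-pentaen-1-yl]benzene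
Conditions: 12, LiN(SiMe3)2, THF, −78 °C; then 11, −78 → 0 °C, dark
Reagents that add atoms: none
Why: Horner–Wadsworth–Emmons olefination with the lithiated allylic phosphonate forms the new disubstituted alkene with (E) selectivity and completes the phenyltetraene without touching the vinyl iodide.

Step 8
Reactants: 13 [(1E,3E,5E,7E,9S,10Z)-5-ethyl-11-iodo-7,9-dimethyltrideca-1,3,5,7,10-pentaen-1-yl]benzene; 14 prop-2-yn-1-ol
Product: 15 (2E,4Z,6S,7E,9E,11E,13E)-4,10-diethyl-2,6,8-trimethyl-14-phenyltetradeca-2,4,7,9,11,13-hexaen-1-ol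
Conditions: 14, Me3Al, Cp2ZrCl2 (cat.), CH2Cl2, 0 °C → rt; then 13, Pd(PPh3)4 (cat.), ZnCl2 (cat.), THF, rt, dark
Reagents that add atoms: trimethylaluminium, C[Al](C)C
Why: Zirconium-catalysed syn-carboalumination of the alkyne gives the (E)-alkenylalane regioselectively (methyl to the internal carbon), and the palladium-catalysed Negishi cross-coupling with the (Z)-vinyl iodide proceeds with retention at both sp2 carbons to give the (2E,4Z)-dienol.

Step 9
Reactants: 15 (2E,4Z,6S,7E,9E,11E,13E)-4,10-diethyl-2,6,8-trimethyl-14-phenyltetradeca-2,4,7,9,11,13-hexaen-1-ol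
Product: 17 (1R,3aR,4R,5S,7aS)-3,5-diethyl-1,4,7-trimethyl-5-[(1E,3E)-4-phenylbuta-1,3-dien-1-yl]-3a,4,5,7a-tetrahydro-1H-indene-4-carbaldehyde, via hexaenal 16 (not isolated)
Conditions: MnO2 (activated, excess), CH2Cl2, rt, dark; filter; dilute with toluene, BHT (cat.), rt → 60 °C
Reagents that add atoms: none
Why: MnO2 oxidises the allylic alcohol to the (E)-enal of 16, which places an activated C2=C3 dienophile three atoms from the C7=C8–C9=C10 diene, and a concerted suprafacial intramolecular Diels–Alder reaction (thermal normal-demand [4+2] cycloaddition of the 1,3,8-nonatriene type) follows. The cyclohexene closes by the C2–C10 and C3–C7 bonds across the diene termini, and the cyclopentene closes in the same event as the tether ring (C3, C4, C5, C6, C7) through the C3–C7 bond, which only the (4Z) geometry allows. The two adjacent quaternary centres (indene C4, C5) follow stereospecifically from the (2E) dienophile and (9E) diene geometries. The trans ring fusion (C3a, C7a) requires the transition state with the formyl group endo and the tether carbon exo, which is favoured by secondary orbital overlap and because the alternative would force the ethyl-bearing tether carbon and the C2 methyl under the diene. The diene face is selected by the C6 methyl stereocentre: 1,3-allylic strain with the C8 methyl keeps C6–H in the diene plane, so the dienophile adds anti to the C6 methyl and the indene C1 methyl ends cis to H7a. Chemoselectivity among the six alkenes is secured by the tether length, since no other diene/dienophile pairing can close a five- or six-membered tether ring.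

Step 10
Reactants: 17 (1R,3aR,4R,5S,7aS)-3,5-diethyl-1,4,7-trimethyl-5-[(1E,3E)-4-phenylbuta-1,3-dien-1-yl]-3a,4,5,7a-tetrahydro-1H-indene-4-carbaldehyde
Product: 18 (1R,3aR,4R,5S,7aS)-3,5-diethyl-1,4,7-trimethyl-5-[(1E,3E)-4-phenylbuta-1,3-dien-1-yl]-3a,4,5,7a-tetrahydro-1H-indene-4-carboxylic acid
Conditions: NaClO2, NaH2PO4, 2-methyl-2-butene, t-BuOH/H2O, 0 °C → rt
Reagents that add atoms: sodium chlorite, [Na+].[O-]Cl=O
Why: Pinnick oxidation converts the hindered aldehyde into the acid under buffered conditions, with 2-methyl-2-butene scavenging hypochlorous acid so that the diene and ring alkenes are spared and no stereocentre can epimerise (C4 is quaternary).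

Compound list
1 | methyl (S)-3-hydroxy-2-methylpropanoate | COC(=O)[C@@H](C)CO | starting material
2 | methyl (S)-3-[(tert-butyldimethylsilyl)oxy]-2-methylpropanoate | COC(=O)[C@@H](C)CO[Si](C)(C)C(C)(C)C | intermediate
3 | (S)-3-[(tert-butyldimethylsilyl)oxy]-2-methylpropanal | O=C[C@@H](C)CO[Si](C)(C)C(C)(C)C | intermediate
4 | propyltriphenylphosphonium bromide | CCC[P+](c1ccccc1)(c1ccccc1)c1ccccc1.[Br-] | starting material
5 | tert-butyl{[(2R,3Z)-4-iodo-2-methylhex-3-en-1-yl]oxy}dimethylsilane | CC/C(I)=C/[C@@H](C)CO[Si](C)(C)C(C)(C)C | intermediate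
6 | (2R,3Z)-4-iodo-2-methylhex-3-en-1-ol | CC/C(I)=C/[C@@H](C)CO | intermediate
7 | 2-(triphenylphosphoranylidene)propanal | CC(C=O)=P(c1ccccc1)(c1ccccc1)c1ccccc1 | starting material
8 | (2R,3Z)-4-iodo-2-methylhex-3-enal | CC/C(I)=C/[C@@H](C)C=O | intermediate
9 | (2E,4S,5Z)-6-iodo-2,4-dimethylocta-2,5-dienal | CC/C(I)=C/[C@@H](C)/C=C(\C)C=O | intermediate
10 | 2-(triphenylphosphoranylidene)butanal | CCC(C=O)=P(c1ccccc1)(c1ccccc1)c1ccccc1 | starting material
11 | (2E,4E,6S,7Z)-2-ethyl-8-iodo-4,6-dimethyldeca-2,4,7-trienal | CC/C(I)=C/[C@@H](C)/C=C(C)/C=C(\CC)C=O | intermediate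
12 | diethyl [(2E)-3-phenylprop-2-en-1-yl]phosphonate | CCOP(=O)(C/C=C/c1ccccc1)OCC | starting material
13 | [(1E,3E,5E,7E,9S,10Z)-5-ethyl-11-iodo-7,9-dimethyltrideca-1,3,5,7,10-pentaen-1-yl]benzene | CC/C(I)=C/[C@@H](C)/C=C(C)/C=C(CC)/C=C/C=C/c1ccccc1 | intermediate
14 | prop-2-yn-1-ol | C#CCO | starting material
15 | (2E,4Z,6S,7E,9E,11E,13E)-4,10-diethyl-2,6,8-trimethyl-14-phenyltetradeca-2,4,7,9,11,13-hexaen-1-ol | OC/C(C)=C/C(CC)=C\[C@@H](C)/C=C(C)/C=C(CC)/C=C/C=C/c1ccccc1 | intermediate
16 | (2E,4Z,6S,7E,9E,11E,13E)-4,10-diethyl-2,6,8-trimethyl-14-phenyltetradeca-2,4,7,9,11,13-hexaenal | O=C/C(C)=C/C(CC)=C\[C@@H](C)/C=C(C)/C=C(CC)/C=C/C=C/c1ccccc1 | intermediate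
17 | (1R,3aR,4R,5S,7aS)-3,5-diethyl-1,4,7-trimethyl-5-[(1E,3E)-4-phenylbuta-1,3-dien-1-yl]-3a,4,5,7a-tetrahydro-1H-indene-4-carbaldehyde | CCC1=C[C@@H](C)[C@@H]2C(C)=C[C@@](/C=C/C=C/c3ccccc3)(CC)[C@](C)(C=O)[C@@H]12 | intermediate
18 | (1R,3aR,4R,5S,7aS)-3,5-diethyl-1,4,7-trimethyl-5-[(1E,3E)-4-phenylbuta-1,3-dien-1-yl]-3a,4,5,7a-tetrahydro-1H-indene-4-carboxylic acid | CCC1=C[C@@H](C)[C@@H]2C(C)=C[C@@](/C=C/C=C/c3ccccc3)(CC)[C@](C)(C(=O)O)[C@@H]12 | target

Total step count: 10
Longest linear sequence: 10 steps (1 to 18)

Steps most likely to fail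

Step 9. The two tether orientations may compete, which would erode the trans ring fusion. If the cycloaddition needs prolonged heating, the hexaenal may also be lost through hydrogen shifts and self-condensation before it cyclises. The fallback moves the cycloaddition to the carboxylic acid oxidation level. Setting out from 15, oxidation with MnO2 at 0 °C and immediate treatment of the cold filtrate with NaClO2, NaH2PO4 and 2-methyl-2-butene would give (2E,4Z,6S,7E,9E,11E,13E)-4,10-diethyl-2,6,8-trimethyl-14-phenyltetradeca-2,4,7,9,11,13-hexaenoic acid F1, which tolerates heating. Its intramolecular Diels–Alder reaction in toluene at 110 °C (BHT), or in water as its sodium salt, would give 18 directly, where the route is rejoined.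

Step 5. Configuration at the α-carbon may be lost, or the β,γ-double bond may migrate into conjugation, while aldehyde 8 waits for the slow formyl ylide. The fallback traps the aldehyde as it forms and reaches the aldehyde oxidation level afterwards. Setting out from 6, Dess–Martin oxidation in the presence of ethyl 2-(triphenylphosphoranylidene)propanoate (CH2Cl2, 0 °C, tandem oxidation–Wittig) would give ethyl (2E,4S,5Z)-6-iodo-2,4-dimethylocta-2,5-dienoate F2. Reduction with i-Bu2AlH (CH2Cl2, −78 °C) would give (2E,4S,5Z)-6-iodo-2,4-dimethylocta-2,5-dien-1-ol F3, and MnO2 (CH2Cl2, rt) would give 9, where the route is rejoined.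

Step 8. Incomplete carboalumination may be carried into the coupling, methyl may be transferred from the excess Me3Al to 13, or transmetalation to the hindered (Z)-iodide may be slow, all in one flask with a light-sensitive pentaene. The fallback makes, purifies and couples the nucleophile as a stannane. Setting out from 14, carboalumination (Me3Al, Cp2ZrCl2) quenched with iodine would give (E)-3-iodo-2-methylprop-2-en-1-ol F4. Palladium-catalysed stannylation ((Bu3Sn)2, PdCl2(PPh3)2, THF) would give (E)-2-methyl-3-(tributylstannyl)prop-2-en-1-ol F5. Stille coupling of F5 with 13 (Pd2(dba)3, AsPh3, CuI, N-methylpyrrolidone, rt) would give 15, where the route is rejoined.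

Further compounds
F1 | step 9 | (2E,4Z,6S,7E,9E,11E,13E)-4,10-diethyl-2,6,8-trimethyl-14-phenyltetradeca-2,4,7,9,11,13-hexaenoic acid | OC(=O)/C(C)=C/C(CC)=C\[C@@H](C)/C=C(C)/C=C(CC)/C=C/C=C/c1ccccc1
F2 | step 5 | ethyl (2E,4S,5Z)-6-iodo-2,4-dimethylocta-2,5-dienoate | CC/C(I)=C/[C@@H](C)/C=C(\C)C(=O)OCC
F3 | step 5 | (2E,4S,5Z)-6-iodo-2,4-dimethylocta-2,5-dien-1-ol | CC/C(I)=C/[C@@H](C)/C=C(\C)CO
F4 | step 8 | (E)-3-iodo-2-methylprop-2-en-1-ol | OC/C(C)=C/I
F5 | step 8 | (E)-2-methyl-3-(tributylstannyl)prop-2-en-1-ol | OC/C(C)=C/[Sn](CCCC)(CCCC)CCCC
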